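**The amounts.** You charge electrophile at 0.10 M and protonated nucleophile at 1.50 equiv, which is 0.150 M. Gas has a held saturation concentration of 26 mM, with none in solution at the start. The west and south-west runs differ from this flask in the protonated nucleophile charge.

common to all: electrophile 0.10 M; gas 26 mM (held)
- west: protonated nucleophile 2.1 equiv; run made earlier
- south-west: protonated nucleophile 3.3 equiv; run made earlier
- flask: protonated nucleophile 1.50 equiv; time 3.0 min

| run | time / min | electrophile / % | target / % |
|---|---|---|---|
| west | 0.833 | 90.6 | 7.0 |
| west | 1.50 | 85.4 | 14.5 |
| west | 2.50 | 74.0 | 25.3 |
| west | 3.00 | 68.4 | 30.8 |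
| south-west | 0.833 | 89.3 | 10.6 |
| south-west | 1.50 | 82.7 | 16.4 |
| south-west | 2.50 | 72.3 | 29.9 |
| south-west | 3.00 | 67.1 | 33.5 |

(scatter of a reading: 1 percentage point)

- at the start none of the gas is in solution
- the earlier runs do not show how much of nucleophile is bound; that part of a forecast is a guess

1. part of the electrophile that has reacted at 3.0 min
2. share of the unused nucleophile that is free and not bound as protonated nucleophile, at 3.0 min

**First instants.** In the west run, electrophile and target together make 97.6% at 0.833 min. So, as far as these readings show, what leaves the electrophile appears as target.

**The middle.** Call k the apparent first-order constant: ln(charged/left) divided by time. In the west run it reads 0.119 /min at 0.833 min and 0.105 /min at 1.50 min. Within the scatter of 1 percentage point, you can treat it as steady so far.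

**The end.** At 3.00 min, k reads 0.127 /min in the west run and 0.133 /min in the south-west run. The second reads larger, but not by much.

**The rule.** Now compare the runs. The apparent order n is the logarithm of the ratio of k divided by the logarithm of the ratio of charges: 0.109. It is a reading, and a small one.

**My reckoning.** Scaling the west k by the charge ratio raised to n gives 0.122 /min for this flask, so 30.7% reacted at 3.0 min. The runs do not show the bound share, so I give no number for it.

**The forecast.** It says 28.5%, below mine, and 15% free, which it calls “largely a guess”.

**The result.**

    electrophile + nucleophile ⇌ acid set free + target (K = 1.27, k = 0.0714 /M/s)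
    nucleophile + acid set free ⇌ protonated nucleophile, settled at all times (K = 390 /M)
    acid set free + free base ⇌ salt of the base, settled at all times (K = 1.27 × 10⁵ /M)
    gas ⇌ free base, rate k4*(csat - [free base]) (kL = 0.0198 /s)

The flask gives 29.7% reacted and 31.9% free. At 3.00 min it holds nucleophile at 0.0384 M, while the neighbouring flask with 0.900 equiv of protonated nucleophile holds 0.0370 M, nearly the same. With n = 0.109, the west k scaled to that neighbour's charge gives 29.3% reacted, and that neighbour reaches 28.3%.

(Readings and results come from a simulation for an exercise; the scatter is artificial.)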